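Maple is the run I lean on for the flask, which differs from it in starting material and not in free catalyst.

| flask | starting material | gas phase | free catalyst | remark | time |
|---|---|---|---|---|---|
| maple | 0.56 M | 28 mM (held) | 0.22 mM | run made earlier |  |
| ash | 0.88 M | 28 mM (held) | 0.22 mM | run made earlier |  |
| cedar | 0.40 M | 28 mM (held) | 0.44 mM | run made earlier |  |
| flask | 0.40 M | 28 mM (held) | 0.22 mM |  | 25 h |

- maple (time / h: target / %): 3.00: 15.3; 6.00: 21.7; 12.0: 26.7; 25.0: 22.3
- ash (time / h: target / %): 3.00: 15.6; 6.00: 21.5; 12.0: 26.1; 25.0: 21.9
- cedar (time / h: target / %): 3.00: 27.8; 6.00: 40.0; 12.0: 42.7; 25.0: 36.0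

(readings scatter by 1 percentage point)

- at the start none of the gas phase is in solution

* the best time, 25 h at the latest, for target
* the amount of target, in percent of the starting material charged, at that time

At 12.0 h ash reads 26.1% and maple 26.7%, though ash is charged with more starting material, so I expect the flask's percentages to follow maple's. But cedar, charged with the flask's starting material and twice its free catalyst, reads 42.7% there, against maple's 26.7%, so I read more catalyst as going with more target. From 3.00 h to 6.00 h, maple gains 41.8% of its first gain and cedar 43.9%, so in these readings the fading keeps about one clock, which I read as catalyst deactivation.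

Maple's highest reading gives 1.41 mM⁻¹ and cedar's gives 1.27 mM⁻¹. That quantity is the reach: the logarithm of one over the share not turned into target at the highest reading, divided by c(free catalyst). With maple's reach I reckon 26.7% for the flask, near 12.0 h. That simply returns maple's reading, since the flask's c(free catalyst) equals maple's.

The forecast says 13.5 h (10.5 h to 17 h) and 27% (25.5% to 28.5%): "The sparse points leave the peak broad." Its time is later than mine.

    gas phase ⇌ dissolved gas, rate k1*(csat - [dissolved gas]) (kL = 0.190 min⁻¹)
    starting material + dissolved gas + free catalyst → free catalyst + target (k = 240 M⁻² min⁻¹)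
    dissolved gas → decomposed reagent (k = 0.00650 min⁻¹)
    free catalyst → spent catalyst (k = 0.00310 min⁻¹)
    dissolved gas + target → over-reaction product (k = 0.0140 M⁻¹ min⁻¹)

The flask gives 26.6% at 12.2 h, with free catalyst down to 10.4% of its charge. Its reach is 1.41 mM⁻¹. The forecast's 27% is wrong for a neighbour of the flask with less free catalyst: with 5.5 × 10⁻⁵ M, maple's reach gives 7.47%, and that neighbour reaches 7.94%.

The runs stem from a simulated flask with constants of no real substance, and the scatter is random.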